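**Plan**
1. Cuts, in target labels: C3–C18 (side lactone, reductive vinylogous Mannich on lactam 25), C13–CH3 (enolate methylation), C9a–C1 (radical ring closure; C1–C3 come from succinic anhydride), C9a=C12 (lactam carbonyl plus enol), C11–C12 (pyruvate aldol), C9–C10 (Ireland–Claisen), N4–C9a (lactamisation).
2. Forward order of rings: azepane (caprolactam 9), hydroxybutenolide (13), cyclopentene by closing C9a=C12 (16), pyrrolidinone by closing C9a–C1 (21), saturation and methylation of the fused lactone (25), side butenolide (29), target 30.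
3. Enabling feature: in 19 the tetrasubstituted C9a=C12 bond lies inside the cyclopentene and outside the keto lactone; it is the β,α pair of the C13 enone and C9a carries N4. A three-atom N4-acyl chain therefore reaches C9a in 5-exo fashion, and its terminal CO2H is the traceless radical source.
4. Stereochemistry: C9 and C10 from the chair Ireland–Claisen with transfer from a CBS-made (S)-carbinol; C11 from a Felkin–Anh aldol; C9a from C9 in the key step; C12 and C13 from the convex face of the cis-fused lactone; C3 and C18 from the Mannich step; C20 from hydrogenation anti to C18.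

Key step: step 11

Labels used in names (none appear in SMILES): pyrrolidine N4–C9a–C1–C2–C3; azepane N4–C5–C6–C7–C8–C9–C9a; cyclopentane C9a–C9–C10(Et)–C11(O)–C12; fused lactone C11–O–C14(=O)–C13(OH)(Me)–C12; side lactone C18(O)–C19–C20(Me)–C21(=O).
Remark: a fused α-keto lactone that carries hydrogen at C12 (20) is expected to rest as its enol (21); step 12 works on either tautomer.

**Step 1**
Reactants: 1 (3E)-hex-3-en-2-one
Product: 2 (2S,3E)-hex-3-en-2-ol
Conditions: (R)-tetrahydro-1-methyl-3,3-diphenyl-1H,3H-pyrrolo[1,2-c][1,3,2]oxazaborole (10 mol %), BH3·SMe2, THF, −20 °C; MeOH, then aqueous work-up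
Reagents that add atoms: none
Why: Corey–Bakshi–Shibata reduction, in which the catalyst–borane complex binds the ketone with the alkenyl group as the large substituent, so hydride should reach one carbonyl face and give the (S)-carbinol, the only stereocentre brought in from outside.

**Step 2**
Reactants: 2 (2S,3E)-hex-3-en-2-ol; 3 6-[(tert-butoxycarbonyl)amino]hexanoic acid
Product: 4 (2S,3E)-hex-3-en-2-yl 6-[(tert-butoxycarbonyl)amino]hexanoate
Conditions: DCC, DMAP (cat.), CH2Cl2, 0 °C → rt
Reagents that add atoms: none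
Why: Steglich esterification acylates the secondary allylic alcohol at oxygen and touches neither the carbinol centre nor the alkene geometry.

**Step 3**
Reactants: 4 (2S,3E)-hex-3-en-2-yl 6-[(tert-butoxycarbonyl)amino]hexanoate
Product: 7 (2R,3R,4E)-2-{4-[(tert-butoxycarbonyl)amino]butyl}-3-ethylhex-4-enoic acid, via silyl ketene acetal 5 (not isolated), via trimethylsilyl ester 6 (not isolated)
Conditions: LDA (2.2 equiv), THF, −78 °C; TMSCl, −78 → 60 °C; aq. citric acid
Reagents that add atoms: none
Why: Ireland–Claisen rearrangement, in which kinetic deprotonation in THF should give the (E)-O-silyl ketene acetal (chain cis to the allylic oxygen) and the chair transition state with the carbinol methyl equatorial transfers the (S)-centre to C9 and C10 in the anti sense (cis on the later cyclopentane) while forming the (E)-propenyl group.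

**Step 4**
Reactants: 7 (2R,3R,4E)-2-{4-[(tert-butoxycarbonyl)amino]butyl}-3-ethylhex-4-enoic acid
Product: 9 (3R)-3-[(3R,4E)-hex-4-en-3-yl]azepan-2-one, via amino acid 8 (not isolated)
Conditions: CF3CO2H, CH2Cl2, 0 °C → rt; evaporate; EDC·HCl, HOBt, iPr2NEt, CH2Cl2 (0.005 M), rt
Reagents that add atoms: none
Why: Boc acidolysis followed by carbodiimide lactamisation at high dilution closes the seven-membered lactam (N4–C9a), and C9 should hold because the activated acid has no N-acyl group able to form an azlactone.

**Step 5**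
Reactants: 9 (3R)-3-[(3R,4E)-hex-4-en-3-yl]azepan-2-one
Product: 10 (2S)-2-[(3R)-2-oxoazepan-3-yl]butanal
Conditions: O3, CH2Cl2/MeOH, −78 °C; Me2S, −78 °C → rt
Reagents that add atoms: ozone, [O-][O+]=O
Why: Ozonolysis with reductive work-up cleaves the disubstituted alkene to the C11 aldehyde and leaves the lactam and both stereocentres untouched.

**Step 6**
Reactants: 10 (2S)-2-[(3R)-2-oxoazepan-3-yl]butanal; 11 methyl 2-[(trimethylsilyl)oxy]prop-2-enoate
Product: 13 (3R)-3-{(1S)-1-[(2R)-4-hydroxy-5-oxo-2,5-dihydrofuran-2-yl]propyl}azepan-2-one, via hydroxy keto ester 12 (not isolated)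
Conditions: BF3·OEt2, CH2Cl2, −78 °C; then CF3CO2H (cat.), CH2Cl2, rt
Reagents that add atoms: none
Why: Mukaiyama aldol addition of the pyruvate enol silane under BF3 should follow the Felkin–Anh model (attack anti to the C9 branch), setting C11 syn to the ethyl group on C10 (trans on the later ring), and acid then lactonises the γ-hydroxy α-keto ester to the enolised keto lactone.

**Step 7**
Reactants: 13 (3R)-3-{(1S)-1-[(2R)-4-hydroxy-5-oxo-2,5-dihydrofuran-2-yl]propyl}azepan-2-one
Product: 14 O-tert-butyldimethylsilyl enol ether of 13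
Conditions: TBSCl, imidazole, DMF, 0 °C → rt
Reagents that add atoms: tert-butyldimethylsilyl chloride, CC(C)(C)[Si](C)(C)Cl
Why: O-Silylation of the acidic enol gives a silyl enol ether that is nucleophilic at C12 and is not triflated in the next step.

**Step 8**
Reactants: 14 O-tert-butyldimethylsilyl enol ether of 13
Product: 16 (9R,10S,11R)-tricyclic NH vinylogous amide with the C9a=C12 bond, via imidoyl triflate 15 (not isolated)
Conditions: Tf2O, 2-fluoropyridine, CH2Cl2, −78 → 0 °C; aq. NaHCO3
Reagents that add atoms: none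
Why: Electrophilic amide activation, in which triflic anhydride turns the secondary lactam into a cyclic imidoyl triflate that C12 of the silyl enol ether attacks in 5-exo fashion (Mukaiyama–Mannich-type addition–elimination), and tautomerisation gives the hydrogen-bonded vinylogous amide.

**Step 9**
Reactants: 16 (9R,10S,11R)-tricyclic NH vinylogous amide; 17 succinic anhydride
Product: 18 N4-(3-carboxypropanoyl) derivative of 16
Conditions: NaH, THF, 0 °C; 17, 0 °C → rt; 1 M HCl
Reagents that add atoms: none
Why: N-Acylation of the sodium salt of the vinylogous amide by ring opening of the anhydride installs C3, C2 and C1 together with the carboxyl that will later leave as CO2.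

**Step 10**
Reactants: 18 N4-(3-carboxypropanoyl) derivative of 16
Product: 19 1,3-dioxoisoindolin-2-yl ester of 18
Conditions: N-hydroxyphthalimide, DIC, CH2Cl2, rt
Reagents that add atoms: N-hydroxyphthalimide, O=C1c2ccccc2C(=O)N1O
Why: Carbodiimide esterification gives the N-(acyloxy)phthalimide, a redox-active ester that fragments on one-electron reduction.

**Step 11**
Reactants: 19 1,3-dioxoisoindolin-2-yl ester of 18
Product: 21 (9R,9aR,10S,11R)-tetracyclic enol lactam, via keto lactone 20 (not isolated)
Conditions: Ru(bpy)3(PF6)2 (1 mol %), Hantzsch ester (1.5 equiv), iPr2NEt·HBF4 (1 equiv), CH2Cl2 (0.01 M), blue LEDs, rt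
Reagents that add atoms: none
Why: One-electron reduction of the phthalimide ester by the photoreduced ruthenium complex releases CO2 and phthalimide and leaves a primary radical at C1, which adds to C9a, the β-carbon of the C9a=C12–C13=O enone, closing the pyrrolidinone; the α-keto radical at C12 is then reduced and protonated by the Hantzsch ester to keto lactone 20, which enolises to 21. The closest known reactions are reductive decarboxylative radical conjugate additions of redox-active esters and 5-exo cyclisations of nitrogen-tethered radicals onto β-aminoacrylates. The ring closes in the 5-exo-trig mode, with the C9a=C12 bond outside the new five-membered ring. The new quaternary centre C9a is controlled by C9: the azepine methylene C8 covers one face of the planar enaminone, so C1 should enter anti to C8 and syn to H9, giving the cis-fused azepane–cyclopentane, while the configuration at C12 does not matter because it is lost in the enol. The step needs attack at C9a in preference to 6-endo attack at C12 and to premature hydrogen transfer to the radical; the first is secured by the enone polarity (nucleophilic alkyl radical, β-carbon) and the shorter tether, the second by high dilution and the weak hydrogen donor.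

**Step 12**
Reactants: 21 (9R,9aR,10S,11R)-tetracyclic enol lactam
Product: 22 (9R,9aR,10S,11R,12R,13S)-13-hydroxy lactone lactam
Conditions: H2 (50 bar), 5% Rh/Al2O3, EtOAc/AcOH, rt
Reagents that add atoms: none
Why: Heterogeneous hydrogenation adds H2 syn across the C12=C13 enol from the convex face of the bicyclic lactone (the face of H11), the only face that leads to a cis-fused system, so H12 and H13 should come out cis to H11 with the C13 hydroxyl endo.

**Step 13**
Reactants: 22 (9R,9aR,10S,11R,12R,13S)-13-hydroxy lactone lactam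
Product: 25 (9R,9aR,10S,11R,12S,13S)-13-hydroxy-13-methyl lactone lactam, via trimethylsilyl ether 23 (not isolated), via methylated trimethylsilyl ether 24 (not isolated)
Conditions: TMSCl, imidazole, CH2Cl2, rt; filter, evaporate; KHMDS, THF, −78 °C, then MeI; 1 M HCl, THF, rt
Reagents that add atoms: iodomethane, CI
Why: After temporary silylation, the lactone enolate (the lactam is far less acidic) is alkylated by iodomethane on the convex face of the cis-fused lactone, which puts the methyl group exo and leaves the oxygen endo, and acid work-up frees the tertiary alcohol.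

**Step 14**
Reactants: 26 3-methylfuran-2(5H)-one
Product: 27 triisopropyl[(3-methylfuran-2-yl)oxy]silane
Conditions: TIPSOTf, Et3N, CH2Cl2, 0 °C
Reagents that add atoms: triisopropylsilyl trifluoromethanesulfonate, CC(C)[Si](OS(=O)(=O)C(F)(F)F)(C(C)C)C(C)C
Why: Soft enolisation and O-silylation of the butenolide gives the 2-silyloxyfuran, a dienolate equivalent that reacts at its C5.

**Step 15**
Reactants: 25 (9R,9aR,10S,11R,12S,13S)-13-hydroxy-13-methyl lactone lactam; 27 triisopropyl[(3-methylfuran-2-yl)oxy]silane
Product: 29 (3S,9R,9aR,10S,11R,12S,13S,18S)-butenolide (30 with a C19=C20 double bond), via silyl hemiaminal 28 (not isolated)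
Conditions: IrCl(CO)(PPh3)2 (1 mol %), (Me2HSi)2O, toluene, rt; then 27, BF3·OEt2, CH2Cl2, −78 °C → rt; aq. NaHCO3
Reagents that add atoms: none
Why: Iridium-catalysed hydrosilylation reduces only the tertiary lactam to an N,O-silyl acetal, and its iminium ion is attacked at C3 by C5 of the silyloxyfuran (vinylogous Mannich reaction) from the pyrrolidine face opposite the C12 lactone, i.e. syn to C9, with the usual threo preference at C18.

**Step 16**
Reactants: 29 (3S,9R,9aR,10S,11R,12S,13S,18S)-butenolide
Product: 30 CNP0260919.4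
Conditions: H2 (1 atm), 10% Pd/C, EtOAc, rt
Reagents that add atoms: none
Why: Hydrogenation of the butenolide from the face opposite its C18 substituent should place the C20 methyl group cis to that substituent.

**Compound list**
1 | (3E)-hex-3-en-2-one | CC(=O)/C=C/CC | starting material
2 | (2S,3E)-hex-3-en-2-ol | C[C@H](O)/C=C/CC | intermediate
3 | 6-[(tert-butoxycarbonyl)amino]hexanoic acid | OC(=O)CCCCCNC(=O)OC(C)(C)C | starting material
4 | (2S,3E)-hex-3-en-2-yl 6-[(tert-butoxycarbonyl)amino]hexanoate | C[C@H](OC(=O)CCCCCNC(=O)OC(C)(C)C)/C=C/CC | intermediate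
5 | (E)-O-trimethylsilyl ketene acetal of 4, chain cis to the allylic oxygen, carbamate N-silylated | C[C@H](O/C(O[Si](C)(C)C)=C\CCCCN([Si](C)(C)C)C(=O)OC(C)(C)C)/C=C/CC | intermediate
6 | trimethylsilyl (2R,3R,4E)-2-{4-[(tert-butoxycarbonyl)(trimethylsilyl)amino]butyl}-3-ethylhex-4-enoate | CC[C@H](/C=C/C)[C@@H](CCCCN([Si](C)(C)C)C(=O)OC(C)(C)C)C(=O)O[Si](C)(C)C | intermediate
7 | (2R,3R,4E)-2-{4-[(tert-butoxycarbonyl)amino]butyl}-3-ethylhex-4-enoic acid | CC[C@H](/C=C/C)[C@@H](CCCCNC(=O)OC(C)(C)C)C(=O)O | intermediate
8 | (2R,3R,4E)-2-(4-aminobutyl)-3-ethylhex-4-enoic acid | CC[C@H](/C=C/C)[C@@H](CCCCN)C(=O)O | intermediate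
9 | (3R)-3-[(3R,4E)-hex-4-en-3-yl]azepan-2-one | CC[C@H](/C=C/C)[C@H]1CCCCNC1=O | intermediate
10 | (2S)-2-[(3R)-2-oxoazepan-3-yl]butanal | CC[C@H](C=O)[C@H]1CCCCNC1=O | intermediate
11 | methyl 2-[(trimethylsilyl)oxy]prop-2-enoate | C=C(O[Si](C)(C)C)C(=O)OC | starting material
12 | methyl (4S,5S)-4-hydroxy-2-oxo-5-[(3R)-2-oxoazepan-3-yl]heptanoate | CC[C@H]([C@@H](O)CC(=O)C(=O)OC)[C@H]1CCCCNC1=O | intermediate
13 | (3R)-3-{(1S)-1-[(2R)-4-hydroxy-5-oxo-2,5-dihydrofuran-2-yl]propyl}azepan-2-one | CC[C@H]([C@H]1OC(=O)C(O)=C1)[C@H]1CCCCNC1=O | intermediate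
14 | (3R)-3-{(1S)-1-[(2R)-4-{[tert-butyl(dimethyl)silyl]oxy}-5-oxo-2,5-dihydrofuran-2-yl]propyl}azepan-2-one | CC[C@H]([C@H]1OC(=O)C(O[Si](C)(C)C(C)(C)C)=C1)[C@H]1CCCCNC1=O | intermediate
15 | (6R)-6-{(1S)-1-[(2R)-4-{[tert-butyl(dimethyl)silyl]oxy}-5-oxo-2,5-dihydrofuran-2-yl]propyl}-3,4,5,6-tetrahydro-2H-azepin-7-yl trifluoromethanesulfonate | CC[C@H]([C@H]1OC(=O)C(O[Si](C)(C)C(C)(C)C)=C1)[C@H]1CCCCN=C1OS(=O)(=O)C(F)(F)F | intermediate
16 | (9R,10S,11R)-tricyclic NH vinylogous amide: azepane N4–C5–C8–C9–C9a, cyclopentene C9a=C12–C11–C10(Et)–C9, keto lactone C11–O–C14(=O)–C13(=O)–C12 | CC[C@@H]1[C@H]2OC(=O)C(=O)C2=C3NCCCC[C@H]13 | intermediate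
17 | succinic anhydride | O=C1CCC(=O)O1 | starting material
18 | 16 acylated at N4 with a 3-carboxypropanoyl group | CC[C@@H]1[C@H]2OC(=O)C(=O)C2=C3N(C(=O)CCC(=O)O)CCCC[C@H]13 | intermediate
19 | 1,3-dioxoisoindolin-2-yl ester of 18 | CC[C@@H]1[C@H]2OC(=O)C(=O)C2=C3N(C(=O)CCC(=O)ON4C(=O)c5ccccc5C4=O)CCCC[C@H]13 | intermediate
20 | (9R,9aR,10S,11R,12S)-tetracyclic keto lactone: γ-lactam N4–C3(=O)–C2–C1–C9a closed, H12 cis to H11, C13 ketone | CC[C@@H]1[C@H]2OC(=O)C(=O)[C@H]2[C@]23CCC(=O)N2CCCC[C@H]13 | intermediate
21 | (9R,9aR,10S,11R)-enol tautomer of 20 (C12=C13–OH) | CC[C@@H]1[C@H]2OC(=O)C(O)=C2[C@]23CCC(=O)N2CCCC[C@H]13 | intermediate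
22 | (9R,9aR,10S,11R,12R,13S)-13-hydroxy lactone lactam: H12 and H13 cis to H11, 13-OH endo | CC[C@@H]1[C@H]2OC(=O)[C@@H](O)[C@H]2[C@]23CCC(=O)N2CCCC[C@H]13 | intermediate
23 | 13-O-trimethylsilyl ether of 22 | CC[C@@H]1[C@H]2OC(=O)[C@@H](O[Si](C)(C)C)[C@H]2[C@]23CCC(=O)N2CCCC[C@H]13 | intermediate
24 | 13-methyl-13-O-trimethylsilyl ether, methyl exo | CC[C@@H]1[C@H]2OC(=O)[C@@](C)(O[Si](C)(C)C)[C@H]2[C@]23CCC(=O)N2CCCC[C@H]13 | intermediate
25 | (9R,9aR,10S,11R,12S,13S)-13-hydroxy-13-methyl lactone lactam: the target without its side lactone, C3 as lactam carbonyl | CC[C@@H]1[C@H]2OC(=O)[C@@](C)(O)[C@H]2[C@]23CCC(=O)N2CCCC[C@H]13 | intermediate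
26 | 3-methylfuran-2(5H)-one | CC1=CCOC1=O | starting material
27 | triisopropyl[(3-methylfuran-2-yl)oxy]silane | Cc1ccoc1O[Si](C(C)C)(C(C)C)C(C)C | intermediate
28 | C3 N,O-silyl acetal of 25 (C3–O–SiMe2–O–SiMe2H) | CC[C@@H]1[C@H]2OC(=O)[C@@](C)(O)[C@H]2[C@]23CCC(O[Si](C)(C)O[SiH](C)C)N2CCCC[C@H]13 | intermediate
29 | (3S,9R,9aR,10S,11R,12S,13S,18S)-butenolide: 30 with a C19=C20 double bond | CC[C@@H]1[C@H]2OC(=O)[C@@](C)(O)[C@H]2[C@]23CC[C@@H]([C@@H]4C=C(C)C(=O)O4)N2CCCC[C@H]13 | intermediate
30 | CNP0260919.4, (3S,9R,9aR,10S,11R,12S,13S,18S,20S) | CC[C@@H]1[C@H]2OC(=O)[C@@](C)(O)[C@H]2[C@]23CC[C@@H]([C@@H]4C[C@H](C)C(=O)O4)N2CCCC[C@H]13 | target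

Total step count: 16. Longest linear sequence: 15 steps (steps 1–13, 15, 16).

**Steps most likely to fail**

Step 11. The primary radical may take up hydrogen, or add 6-endo at C12, before it closes onto the fully substituted C9a; attack on the wrong face would give the trans-fused system. The fallback forms the same bond by a polar, intermolecular addition and closes the ring through the amide bond instead. It sets out from 16. Boc2O and DMAP give the N-Boc vinylogous amide F1. Hosomi–Sakurai conjugate allylation (allyltrimethylsilane, TiCl4, CH2Cl2, −78 °C) adds the allyl group to C9a anti to C8 and gives the C9a-allyl enol F2. Hydroboration–oxidation (9-BBN, then NaBO3) gives the primary alcohol F3, and oxidation (TEMPO, PhI(OAc)2, MeCN/H2O) gives the acid F4. Trifluoroacetic acid followed by EDC closes the N4–C3 lactam and comes back to the route at 21.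

Step 8. The activated lactam may lose its α-hydrogen (erasing C9) or be captured at oxygen before C12 attacks. The fallback uses the classical lactim ether condensation with an active methylene partner. It sets out from 14. Trimethyloxonium tetrafluoroborate (CH2Cl2, then K2CO3) gives the O-methyl lactim ether F5. Bu4NF in THF (rt → 50 °C) then frees the enolate, which condenses at C9a with loss of methanol and comes back to the route at 16.

Step 15. The furan may enter C3 from the face syn to C12, or give the erythro arrangement at C18. The fallback delivers hydrogen instead of carbon to C3, so the same facial bias would then give the required epimer. It sets out from 25. Lawesson's reagent (toluene, 80 °C) gives the thiolactam F6. S-Alkylation with 5-bromo-3-methylfuran-2(5H)-one followed by PPh3 and Et3N (Eschenmoser sulfide contraction) gives the C3=C18 alkylidene butenolide F7 with N4 trans to the ring oxygen. Hydrogenation (H2, Rh/Al2O3, EtOAc) adds syn across C3=C18 and then across C19=C20 and comes back to the route at 30.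

**Further compounds**
F1 | step 11 | N4-Boc derivative of 16 | CC[C@@H]1[C@H]2OC(=O)C(=O)C2=C3N(C(=O)OC(C)(C)C)CCCC[C@H]13
F2 | step 11 | C9a-allyl N4-Boc enol lactone (allyl anti to C8) | CC[C@@H]1[C@H]2OC(=O)C(O)=C2[C@]3(CC=C)N(C(=O)OC(C)(C)C)CCCC[C@H]13
F3 | step 11 | C9a-(3-hydroxypropyl) N4-Boc enol lactone | CC[C@@H]1[C@H]2OC(=O)C(O)=C2[C@]3(CCCO)N(C(=O)OC(C)(C)C)CCCC[C@H]13
F4 | step 11 | C9a-(2-carboxyethyl) N4-Boc enol lactone | CC[C@@H]1[C@H]2OC(=O)C(O)=C2[C@]3(CCC(=O)O)N(C(=O)OC(C)(C)C)CCCC[C@H]13
F5 | step 8 | O-methyl lactim ether of 14 | CC[C@H]([C@H]1OC(=O)C(O[Si](C)(C)C(C)(C)C)=C1)[C@H]1CCCCN=C1OC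
F6 | step 15 | C3 thiolactam of 25 | CC[C@@H]1[C@H]2OC(=O)[C@@](C)(O)[C@H]2[C@]23CCC(=S)N2CCCC[C@H]13
F7 | step 15 | C3=C18 alkylidene butenolide (N4 trans to the ring oxygen) | CC[C@@H]1[C@H]2OC(=O)[C@@](C)(O)[C@H]2[C@]23CC/C(=C4/C=C(C)C(=O)O4)N2CCCC[C@H]13
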